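19.4 min is the number I carry: the Monday clock, meaning time multiplied by catalyst charge and divided by Monday's charge, here for the flask at 40 min.

all flasks: substrate 0.42 M

| flask | catalyst | remark | time |
|---|---|---|---|
| Friday's | 32 mM | run made earlier |  |
| Monday's | 130 mM | run made earlier |  |
| flask | 63 mM |  | 40 min |

| run | time / min | target / % | isomer of the product / % |
|---|---|---|---|
| Friday's | 1.50 | 28.4 | 2.0 |
| Friday's | 5.00 | 28.9 | 3.8 |
| Friday's | 8.00 | 28.5 | 4.4 |
| Friday's | 12.0 | 28.8 | 5.9 |
| Friday's | 20.0 | 28.0 | 8.4 |
| Friday's | 25.0 | 26.6 | 9.5 |
| Monday's | 1.50 | 27.6 | 5.4 |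
| Monday's | 5.00 | 27.7 | 9.2 |
| Monday's | 8.00 | 27.1 | 10.7 |
| Monday's | 12.0 | 26.7 | 11.9 |
| Monday's | 20.0 | 26.3 | 13.2 |
| Monday's | 25.0 | 26.5 | 13.8 |

(scatter of a reading: 0.5 percentage points)

- ratio of target to isomer of the product at 0.80 s
- ratio of target to isomer of the product at 40 s
- ratio of target to isomer of the product at 40 min

- what was read earlier has a scatter of 0.5 percentage points, one standard deviation

My bench rule is that runs with equal [substrate] read alike at equal Monday clock. Friday's run tests it: its reading at 25.0 min has clock 6.15 min, later than Monday's reading at 5.00 min and earlier than the one at 8.00 min. Its isomer, 9.5%, is more than Monday's 9.2% and less than Monday's 10.7%. So I read the flask at 40 min off Monday's run at 20.0 min: target 26.3%, isomer 13.2%, a read ratio of 1.99.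

The rule fails at lower clocks: Friday's reading at 8.00 min has clock 1.97 min, later than Monday's reading at 1.50 min, yet its isomer, 4.4%, is less than Monday's 5.4%. The flask reaches that clock at 4.06 min. The time 40 s is 0.164 of that and 0.80 s is 0.00328 of it, so I commit to no ratio at either. That early stretch is kinetic control, a race of rates.

The forecast gives 14, 11 and 1.95, the first “assuming the early ratio is fixed by parallel formation”. Where I give no figure, it gives two.

The flask gives 2.27, 9.60 and 2.04.

    substrate ⇌ target (K = 0.438, k = 0.0128 /s)
    target + catalyst ⇌ isomer of the product + catalyst, rate k2*[catalyst]*[target] forward; the back reaction follows from the equilibrium constant (K = 0.509, k = 0.0189 /M/s)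
    isomer of the product + catalyst ⇌ substrate + catalyst, rate k3*[catalyst]*[isomer of the product] forward; the back reaction follows from the equilibrium constant (k = 0.451 /M/s)
    catalyst ⇌ dormant form (K = 25.0, k = 0.299 /s)

At clock 19.4 min the flask ends at 2.04, beside my 1.99. At 0.80 s, shorter than the 2.23 s relaxation half-life of catalyst and dormant form, the forecast stands 6.17 times above the flask; by 4.00 min the flask holds catalyst 3.85% and dormant form 96.2%. The neighbour charged with 0.25 M of catalyst has clock 76.9 min at 40 min, later than Monday's last reading at 25.0 min, whose ratio reads 1.92. That neighbour ends at ratio 1.96, with isomer 13.4%.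

(The data are calculated with made-up constants; scatter was added.)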